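## Structural features

Lobatin B is a furanoheliangolide. Its ten-membered carbocycle (C1–C10) is bridged by an oxygen between C3 and C10, so that O, C10, C1 (ketone), C2 and C3 form a 3(2H)-furanone, and its C6–C7 bond is shared with an α-methylene-γ-butyrolactone (C11–C13, lactone oxygen on C6). The furanone continues through C3–C4 into the Z trisubstituted C4=C5 alkene, giving a cross-conjugated dienone that ends at the allylic lactone carbinol C6. Five stereocentres stand in a row from C6 to C10 (6R,7S,8S,9R,10R): the lactone is trans-fused (H6 and H7 anti), C8 carries the isovalerate, C9 a free secondary hydroxyl, and C10 is quaternary (methyl, furanone oxygen, C1 carbonyl). The fragile groups are the exocyclic methylene lactone (Michael acceptor, alkene migration under base), the C8 ester beside the free C9 hydroxyl (acyl migration, hydrolysis), the allylic C6–O lactone bond and the vinylogous ester of the furanone. The real difficulty is twofold: a medium ring holding four sp2 carbons, a cis alkene and a transannular ether bridge, and the C8/C9/C10 oxygens, which must end as ester, free hydroxyl and ring ether. The key step exploits that C3, the furanone carbon bonded to C4, can be an aldehyde on a C1≡C2 alkyne before the furanone exists, so a vinyl nucleophile at C4 can close the ring at C3–C4 and the alkyne then serves as the latent C1 ketone and C2=C3 enol ether.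

## Logic of the disconnections

**28 to 26.** The enol ether bond O10–C3 is cut and the C1 carbonyl oxygen is returned to water, so C1–C2 becomes an alkyne and C3 a ketone. This removes the transannular bridge and leaves a monocarbocyclic γ-hydroxy ynone with all five stereocentres in place. The forward step must put water on C1 only (the β-carbon of the ynone) and let O10 (five-membered closure) rather than O9 (six-membered closure) add to C3.

**26 to 24 (through 25).** No skeletal bond is cut. The C9/C10 diol is masked as a cis-fused isopropylidene acetal and the C3 ketone is taken back to a carbinol. The acetal both protects and holds C8 and C1 gauche; the carbinol is what a carbonyl addition delivers. The forward steps need an oxidation mild enough for a strained enynol and an acetal hydrolysis that spares the ester and the lactone.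

**24 to 23.** The C3–C4 bond is cut, opening the ten-membered ring to a Z-vinyl iodide and an ynal. The geometry of C4=C5 is then fixed in an acyclic fragment, and the nucleophile is one that ignores esters and the methylene lactone. The forward step must close a strained ring in preference to oligomerising and must add 1,2 to the aldehyde only.

**23 to 18 (through 22, 21, 20, 19).** The C3 aldehyde goes back to a 4-methoxybenzyl ether, the C9/C10 acetal is removed, the O8–acyl bond is cut, and the acetal is placed on O8/O9. This returns the chain to the protecting pattern that the chiral pool supplies. The forward sequence must acylate O8 in the presence of O9 and the tertiary O10.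

**18 to 16 (through 17).** The alkyl–oxygen bond C6–O of the lactone is cut with inversion at C6. Closed transition states of 2-(alkoxycarbonyl)allyl metals whose C7 substituent is cis to the metallated methylene give the 6,7-syn adduct, which would close to a cis lactone with retention; the trans lactone is therefore made by inverting C6. The forward step must be a clean SN2 displacement at an allylic carbinol.

**16 to 11 and 15.** The C6–C7 bond is cut, dividing the molecule into a four-carbon Z-iodoenal and an allyl bromide that holds C7–C13 and C1–C3. This is the most convergent cut, and it builds the methylene lactone carbons in one step. The forward step must give 6,7-syn and the correct C7 face under control of C8.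

**11 to 8 and 9 (through 10).** The C7–C11 bond and the C13–Br bond are cut, leaving a C7 aldehyde and methyl acrylate. The forward steps must not epimerise C8, and the bromide must be formed with allylic transposition.

**8 to 3 and 5 (through 7).** The C10–C1 bond is cut, leaving a methyl ketone and a protected propargyl alcohol acetylide, and the C7 aldehyde goes back to an amide. The forward addition must be Felkin–Anh selective to set C10 and must leave the amide untouched.

**3 to 1 (through 2).** The C10–methyl bond is cut, leading back to a C2-symmetric tartrate derivative that supplies C8 and C9. The forward step must add one methyl group to one of two identical termini.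

**15 to 12 (through 14), and 5 to 4.** The C4–I bond and the O–benzyl bond are cut. The forward hydroalumination must be trans and regioselective so that iodine and the carbinol carbon end up cis.

## Other disconnections considered

**Alternative 1:** The C2–C3 bond is cut. In the forward direction the nine-membered lactone A2 (C3 as the lactone carbonyl on the tertiary O10, C1–C2 as an acetyl group on C10) is treated with LiN(SiMe3)2; the C2 enolate attacks C3 through a five-membered transition state (an O-to-C acyl transfer of the Baker–Venkataraman kind), and acid then closes and dehydrates the β-diketone to the furanone A1.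
- In its favour: the carbocycle arises by ring expansion rather than end-to-end closure, no strained cycloalkyne is involved, and the C10–O bond is already in place, so O9 cannot compete.
- Against it: A2 is a nine-membered lactone of a tertiary alcohol with a Z-enoate, itself a hard medium-ring esterification. The strong base forces the C11 methylene and the C8 ester to be absent, so methylenation, acetal removal and O8-selective acylation must follow on the finished skeleton.
- Comparison: on mechanism the acyl transfer is the better ring-forming event and avoids both the chromium excess and the gold step; on structure it moves the medium-ring problem into a lactonisation that is probably no easier than the closure of 23; on step economy it is equal at best, because three or four late steps follow A1 against three after 24.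

**Alternative 2:** The C8–C9 bond is cut. In the forward direction SmI2 reduces both aldehydes of the seco dialdehyde A4 to ketyls, which couple to the bicyclic diol A3.
- In its favour: the ring and two stereocentres form in one step, the furanone and the Z alkene are already present, and no chiral pool is needed for C8/C9.
- Against it: the C1 ketone bears an α-oxygen (C10–O) and lies next to the C9 aldehyde, so reductive C10–O cleavage and β-elimination from the C9 ketyl compete, and the dienone is reducible. The threo (8S,9R) diol is not assured in a medium ring. A3 still needs O8-selective acylation and methylenation.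
- Comparison: on structure it is the better plan in that its key step creates two lasting stereocentres, where step 18 creates one that is later erased; on mechanism its chemoselectivity is weaker than that of an organochromium addition; on step economy it is worse after the key step.

**Alternative 3:** The C4=C5 bond is cut. In the forward direction the second-generation Grubbs catalyst loads on the C6 vinyl group of the diene A6 and closes onto the isopropenyl group on the furanone, giving lobatin B 9-triethylsilyl ether A5 with loss of ethylene.
- In its favour: A5 is one desilylation from the target, which is the best end-game economy of all the plans and clearly better than the three steps after 24. The furanone is made on an acyclic precursor, and O9 is protected when it forms.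
- Against it: a trisubstituted alkene in a ten-membered ring must form from a 1,1-disubstituted, electron-poor alkene; the Z geometry is left to ring strain; the exocyclic methylene of the lactone is a second 1,1-disubstituted alkene that can engage or isomerise under ruthenium hydrides.
- Comparison: functional-group tolerance is equal; on structure the chosen plan is safer, because the alkene geometry is fixed in the vinyl iodide before the ring exists; on step economy after the key step Alternative 3 is better.

Key step: step 18

Assumption: 1 is bought as such, atoms carry germacrane numbers throughout, and 24 is carried as a mixture of C3 epimers (its SMILES has no descriptor at C3).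

Remark on the chemistry: two separate silyl ethers on O9 and O10 would favour the extended anti conformer about C9–C10; 23 therefore carries a cis-dioxolane there, which holds C8 and C1 gauche. The C6–C10 configurations and the Z alkene of 23 and 24 were checked centre by centre against 28.

## Route

Step 1
Reactants: 1 dimethyl 2,3-O-isopropylidene-L-tartrate
Product: 2 bis-Weinreb amide
Conditions: MeNH(OMe)·HCl, iPrMgCl, THF, −20 to 0 °C
Reagents that add atoms: N,O-dimethylhydroxylamine hydrochloride, Cl.CNOC
Why: Aminolysis of both esters by the chloromagnesium amide (Weinreb amide formation); the trans-dioxolane centres are also the thermodynamic ones, so they should not epimerise.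

Step 2
Reactants: 2 bis-Weinreb amide
Product: 3 keto Weinreb amide
Conditions: MeMgBr (1.05 equiv), THF, −78 to −40 °C; aq. NH4Cl
Reagents that add atoms: methylmagnesium bromide, C[Mg]Br
Why: Grignard addition to a Weinreb amide stops at the magnesium-chelated tetrahedral adduct; with one equivalent at low temperature this anionic adduct should shield the second amide, so mono-addition should dominate and unreacted 2 can be recycled.

Step 3
Reactants: 4 propargyl alcohol
Product: 5 4-methoxybenzyl propargyl ether
Conditions: NaH, 4-MeOC6H4CH2Cl, Bu4NI (cat.), THF, 0 °C to rt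
Reagents that add atoms: 4-methoxybenzyl chloride, COc1ccc(CCl)cc1
Why: Williamson ether synthesis; the ether survives base, hydride, acid and later leaves under neutral oxidative conditions.

Step 4
Reactants: 5 4-methoxybenzyl propargyl ether; 3 keto Weinreb amide
Product: 7 (10S)-tertiary propargylic alcohol, via lithium acetylide 6 (not isolated)
Conditions: 5, n-BuLi, THF, −78 °C; then 3, −78 °C; aq. NH4Cl
Reagents that add atoms: none
Why: Acetylide 1,2-addition to the ketone is much faster than to the Weinreb amide at −78 °C. Under Felkin–Anh control (C9–O bond anti to the nucleophile, approach past H9, lithium in THF a poor chelator) the 9,10-anti carbinol with 10S configuration should result.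

Step 5
Reactants: 7 (10S)-tertiary propargylic alcohol
Product: 8 C7 aldehyde
Conditions: iBu2AlH (3 equiv), THF, −78 °C; aq. KNaC4H4O6
Reagents that add atoms: none
Why: Hydride reduction of the Weinreb amide stops at the chelated hemiaminal and gives the aldehyde on work-up; the trans-dioxolane disfavours lactol formation with the C10 hydroxyl and epimerisation at C8.

Step 6
Reactants: 8 C7 aldehyde; 9 methyl acrylate
Product: 10 Morita–Baylis–Hillman adduct (both C7 epimers)
Conditions: DABCO, 1,4-dioxane/H2O (1:1), rt
Reagents that add atoms: none
Why: Morita–Baylis–Hillman reaction, which is fast for α-alkoxy aldehydes; the C7 carbinol configuration is irrelevant because C7 becomes sp2 in step 7.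

Step 7
Reactants: 10 Morita–Baylis–Hillman adduct
Product: 11 (Z)-2-(bromomethyl)enoate
Conditions: NBS, Me2S, CH2Cl2, −20 °C to rt
Reagents that add atoms: N-bromosuccinimide, O=C1CCC(=O)N1Br
Why: Corey–Kim activation of the secondary allylic hydroxyl and SN2′ attack of bromide at the methylene terminus; the conjugated Z isomer (C8 cis to CH2Br) is the favoured one, and the tertiary hydroxyl and the acetal are untouched under these neutral conditions.

Step 8
Reactants: 12 but-2-yn-1-ol
Product: 14 (Z)-3-iodobut-2-en-1-ol, via cyclic vinylalanate 13 (not isolated)
Conditions: NaAlH2(OCH2CH2OMe)2, THF, 0 °C to rt; then I2, −78 to 0 °C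
Reagents that add atoms: iodine, [I][I]
Why: Hydroxyl-directed trans-hydroalumination places hydride on C5 and aluminium on C4 in a five-membered alanate; iodinolysis with retention gives the Z iodide (iodine cis to the carbinol carbon).

Step 9
Reactants: 14 (Z)-3-iodobut-2-en-1-ol
Product: 15 (Z)-3-iodobut-2-enal
Conditions: MnO2, CH2Cl2, rt, dark
Reagents that add atoms: none
Why: Neutral allylic oxidation that keeps the Z geometry; the labile enal is used directly in solution.

Step 10
Reactants: 11 (Z)-2-(bromomethyl)enoate; 15 (Z)-3-iodobut-2-enal
Product: 16 6,7-syn hydroxy ester (6R,7S)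
Conditions: In powder, THF/H2O (1:1), rt
Reagents that add atoms: none
Why: Barbier allylation: the allylindium adds through C7 in a chair transition state with the C8 substituent axial (it is cis to the metallated methylene), which should give the 6,7-syn adduct. With H8 in the alkene plane (allylic 1,3-strain), O8 on the indium-bearing face and the C9 branch shielding the other face, the aldehyde should bond to C7 on the O8 face (7S). The vinyl iodide, acetal and ether are inert to indium.

Step 11
Reactants: 16 6,7-syn hydroxy ester
Product: 17 hydroxy acid
Conditions: LiOH, THF/H2O (3:1), 0 °C to rt; then 0.5 M HCl to pH 4, 0 °C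
Reagents that add atoms: lithium hydroxide, [Li+].[OH-]
Why: Saponification of the methyl ester (and of any cis lactone formed in step 10); cold, mild acidification and immediate use limit lactonisation with retention.

Step 12
Reactants: 17 hydroxy acid
Product: 18 trans lactone (6S,7S)
Conditions: PPh3, DIAD, THF (0.02 M), 0 °C to rt
Reagents that add atoms: none
Why: Mitsunobu lactonisation: the allylic C6 hydroxyl is activated as the oxyphosphonium ion and displaced by the carboxylate (5-exo-tet) with inversion, which turns the syn adduct into the trans lactone with the natural C6 configuration; the tertiary hydroxyl does not react.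

Step 13
Reactants: 18 trans lactone
Product: 19 8,9,10-triol
Conditions: AcOH/H2O (4:1), 50 °C
Reagents that add atoms: none
Why: Acid hydrolysis of the isopropylidene acetal; the benzyl-type ether, the lactone and the vinyl iodide tolerate aqueous acetic acid.

Step 14
Reactants: 19 8,9,10-triol
Product: 20 C8 isovalerate
Conditions: (iPrCH2CO)2O (1.05 equiv), pyridine, DMAP (cat.), CH2Cl2, −20 °C
Reagents that add atoms: isovaleric anhydride, CC(C)CC(=O)OC(=O)CC(C)C
Why: Nucleophilic-catalysed acylation should favour O8, since O9 is neopentylic (next to the quaternary C10) and the tertiary O10 is inert; O8 is also the less hindered, thermodynamically preferred site if the acyl group migrates.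

Step 15
Reactants: 20 C8 isovalerate
Product: 21 9,10-acetonide
Conditions: 2-methoxypropene, PPTS (cat.), CH2Cl2, 0 °C to rt
Reagents that add atoms: 2-methoxypropene, COC(C)=C
Why: Acid-catalysed acetal formation on the only remaining 1,2-diol; the dioxolane carries C8 and the alkyne cis.

Step 16
Reactants: 21 9,10-acetonide
Product: 22 propargylic alcohol
Conditions: DDQ, CH2Cl2/pH 7 buffer (10:1), 0 °C to rt
Reagents that add atoms: none
Why: Oxidative cleavage of the 4-methoxybenzyl ether by benzylic hydride abstraction and hydrolysis; ester, lactone, acetal and vinyl iodide are unaffected.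

Step 17
Reactants: 22 propargylic alcohol
Product: 23 seco (Z)-vinyl iodide ynal
Conditions: MnO2, CH2Cl2, rt
Reagents that add atoms: none
Why: Selective oxidation of the activated primary propargylic alcohol under neutral conditions; the ynal is taken on without storage.

Step 18
Reactants: 23 seco (Z)-vinyl iodide ynal
Product: 24 cyclodec-4-en-1-yn-3-ol
Conditions: CrCl2 (10 equiv), NiCl2 (0.1 equiv), degassed DMSO/THF (3:1), 2 mM, slow addition, rt
Reagents that add atoms: none
Why: Nozaki–Hiyama–Kishi reaction: zerovalent nickel, formed from NiCl2 by divalent chromium, inserts into the C4–I bond with retention of the Z geometry, transmetalation to trivalent chromium gives the alkenylchromium species, and this adds to the chromium-bound C3 aldehyde to give the chromium alkoxide of 24. The closest known reaction type is the chromium/nickel-mediated macrocyclisation of vinyl iodides onto aldehydes. The ten-membered ring closes in a 10-exo-trig mode (C4 attacks the C3 carbonyl carbon, the C=O bond stays outside the ring). Closure is helped by three rigid elements of 23: the Z alkene that turns C4 towards the chain, the cis-dioxolane that holds C8 and C1 gauche, and the linear C10–C1≡C2–C3 rod that spans the ring without transannular hydrogens; high dilution suppresses intermolecular coupling. The new C3 stereocentre is set by the ring conformation at the moment of addition (substrate control), and either epimer serves because C3 becomes a ketone in step 19. The step needs 1,2-addition to the aldehyde only: alkenylchromium reagents are unreactive towards the methylene lactone, the isovalerate, the acetal and the internal alkyne, and are too weakly basic to move the ester or epimerise C7. The C4=C5 geometry is carried over unchanged from the vinyl iodide.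

Step 19
Reactants: 24 cyclodec-4-en-1-yn-3-ol
Product: 25 cyclic enynone
Conditions: MnO2, CH2Cl2, rt
Reagents that add atoms: none
Why: Oxidation of a secondary alcohol that is both allylic and propargylic; both C3 epimers converge on one ketone.

Step 20
Reactants: 25 cyclic enynone
Product: 26 γ-hydroxy ynone 9,10-diol
Conditions: TFA/H2O (4:1), CH2Cl2, 0 °C
Reagents that add atoms: none
Why: Acid hydrolysis of the acetal; ionisation at C10–O or C6–O is disfavoured because both would place a cation next to the electron-poor ynone or dienone, and the ester and methylene lactone are acid-stable.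

Step 21
Reactants: 26 γ-hydroxy ynone 9,10-diol
Product: 28 lobatin B, via 1,3-diketone 27 (not isolated)
Conditions: Ph3PAuCl (5 mol%), AgOTf (5 mol%), H2O (2 equiv), toluene, rt
Reagents that add atoms: water, O
Why: Gold-catalysed cyclisation of a γ-hydroxy ynone to a 3(2H)-furanone: monovalent gold activates the alkyne, water adds to the β-carbon C1, and the α-hydroxyl O10 of the resulting 1,3-diketone closes the five-membered hemiketal on C3 and loses water. The five-membered closure through O10 is expected to outrun the six-membered one through O9, and no stereocentre is touched.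

## Compound list

1 | dimethyl (4R,5R)-2,2-dimethyl-1,3-dioxolane-4,5-dicarboxylate (dimethyl 2,3-O-isopropylidene-L-tartrate) | COC(=O)[C@@H]1OC(C)(C)O[C@H]1C(=O)OC | starting material
2 | (4R,5R)-N4,N5-dimethoxy-N4,N5,2,2-tetramethyl-1,3-dioxolane-4,5-dicarboxamide | CON(C)C(=O)[C@@H]1OC(C)(C)O[C@H]1C(=O)N(C)OC | intermediate
3 | (4R,5R)-5-acetyl-N-methoxy-N,2,2-trimethyl-1,3-dioxolane-4-carboxamide | CON(C)C(=O)[C@@H]1OC(C)(C)O[C@H]1C(C)=O | intermediate
4 | prop-2-yn-1-ol (propargyl alcohol) | C#CCO | starting material
5 | 1-methoxy-4-[(prop-2-yn-1-yloxy)methyl]benzene | C#CCOCc1ccc(OC)cc1 | intermediate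
6 | lithium acetylide of 5 | [Li]C#CCOCc1ccc(OC)cc1 | intermediate (not isolated)
7 | (4R,5R)-5-[(2S)-2-hydroxy-5-(4-methoxybenzyloxy)pent-3-yn-2-yl]-N-methoxy-N,2,2-trimethyl-1,3-dioxolane-4-carboxamide (germacrane 8R,9R,10S) | CON(C)C(=O)[C@@H]1OC(C)(C)O[C@H]1[C@@](C)(O)C#CCOCc1ccc(OC)cc1 | intermediate
8 | (4R,5R)-5-[(2S)-2-hydroxy-5-(4-methoxybenzyloxy)pent-3-yn-2-yl]-2,2-dimethyl-1,3-dioxolane-4-carbaldehyde | O=C[C@@H]1OC(C)(C)O[C@H]1[C@@](C)(O)C#CCOCc1ccc(OC)cc1 | intermediate
9 | methyl acrylate | C=CC(=O)OC | starting material
10 | methyl 2-[hydroxy{(4S,5R)-5-[(2S)-2-hydroxy-5-(4-methoxybenzyloxy)pent-3-yn-2-yl]-2,2-dimethyl-1,3-dioxolan-4-yl}methyl]prop-2-enoate, both C7 epimers | COC(=O)C(=C)C(O)[C@@H]1OC(C)(C)O[C@H]1[C@@](C)(O)C#CCOCc1ccc(OC)cc1 | intermediate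
11 | methyl (2Z)-2-(bromomethyl)-3-{(4S,5R)-5-[(2S)-2-hydroxy-5-(4-methoxybenzyloxy)pent-3-yn-2-yl]-2,2-dimethyl-1,3-dioxolan-4-yl}prop-2-enoate | COC(=O)/C(CBr)=C/[C@@H]1OC(C)(C)O[C@H]1[C@@](C)(O)C#CCOCc1ccc(OC)cc1 | intermediate
12 | but-2-yn-1-ol | CC#CCO | starting material
13 | sodium 2,2-bis(2-methoxyethoxy)-3-methyl-2,5-dihydro-1,2-oxaalumol-2-uide (cyclic vinylalanate) | CC1=CCO[Al-]1(OCCOC)OCCOC.[Na+] | intermediate (not isolated)
14 | (2Z)-3-iodobut-2-en-1-ol | C/C(I)=C/CO | intermediate
15 | (2Z)-3-iodobut-2-enal | C/C(I)=C/C=O | intermediate
16 | methyl (3S,4R,5Z)-4-hydroxy-3-{(4S,5R)-5-[(2S)-2-hydroxy-5-(4-methoxybenzyloxy)pent-3-yn-2-yl]-2,2-dimethyl-1,3-dioxolan-4-yl}-6-iodo-2-methylidenehept-5-enoate (germacrane 6R,7S; 6,7-syn) | I/C(C)=C\[C@H](O)[C@H](C(=C)C(=O)OC)[C@@H]1OC(C)(C)O[C@H]1[C@@](C)(O)C#CCOCc1ccc(OC)cc1 | intermediate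
17 | the carboxylic acid corresponding to 16, (3S,4R,5Z) | I/C(C)=C\[C@H](O)[C@H](C(=C)C(=O)O)[C@@H]1OC(C)(C)O[C@H]1[C@@](C)(O)C#CCOCc1ccc(OC)cc1 | intermediate
18 | (4S,5S)-4-{(4S,5R)-5-[(2S)-2-hydroxy-5-(4-methoxybenzyloxy)pent-3-yn-2-yl]-2,2-dimethyl-1,3-dioxolan-4-yl}-5-[(1Z)-2-iodoprop-1-en-1-yl]-3-methylideneoxolan-2-one (trans lactone, germacrane 6S,7S,8S,9R,10S) | I/C(C)=C\[C@H]1OC(=O)C(=C)[C@@H]1[C@@H]2OC(C)(C)O[C@H]2[C@@](C)(O)C#CCOCc3ccc(OC)cc3 | intermediate
19 | (4R,5S)-5-[(1Z)-2-iodoprop-1-en-1-yl]-3-methylidene-4-[(1S,2R,3S)-1,2,3-trihydroxy-6-(4-methoxybenzyloxy)-3-methylhex-4-yn-1-yl]oxolan-2-one (8,9,10-triol) | I/C(C)=C\[C@H]1OC(=O)C(=C)[C@@H]1[C@H](O)[C@@H](O)[C@@](C)(O)C#CCOCc2ccc(OC)cc2 | intermediate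
20 | 8-O-(3-methylbutanoyl) derivative of 19, hydroxyls on C9 and C10 free (germacrane 6S,7S,8S,9R,10S) | I/C(C)=C\[C@H]1OC(=O)C(=C)[C@@H]1[C@H](OC(=O)CC(C)C)[C@@H](O)[C@@](C)(O)C#CCOCc2ccc(OC)cc2 | intermediate
21 | 9,10-O-isopropylidene derivative of 20 (cis-dioxolane, C8 and the alkyne cis) | I/C(C)=C\[C@H]1OC(=O)C(=C)[C@@H]1[C@H](OC(=O)CC(C)C)[C@H]2OC(C)(C)O[C@@]2(C)C#CCOCc3ccc(OC)cc3 | intermediate
22 | C3 primary propargylic alcohol from 21 | I/C(C)=C\[C@H]1OC(=O)C(=C)[C@@H]1[C@H](OC(=O)CC(C)C)[C@H]2OC(C)(C)O[C@@]2(C)C#CCO | intermediate
23 | seco (Z)-vinyl iodide ynal: trans methylene lactone with the (Z)-2-iodoprop-1-enyl group on C6, C8 isovalerate, 9,10-acetonide, C10–C≡C–CHO (6S,7S,8S,9R,10S) | I/C(C)=C\[C@H]1OC(=O)C(=C)[C@@H]1[C@H](OC(=O)CC(C)C)[C@H]2OC(C)(C)O[C@@]2(C)C#CC=O | intermediate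
24 | (4Z)-cyclodec-4-en-1-yn-3-ol fused to the methylene lactone at C6–C7, C8 isovalerate, 9,10-acetonide (6R,7S,8S,9R,10S; C3 epimers) | C/C1=C/[C@H]2OC(=O)C(=C)[C@@H]2[C@H](OC(=O)CC(C)C)[C@H]3OC(C)(C)O[C@@]3(C)C#CC1O | intermediate
25 | the C3 ketone of 24 (cyclic enynone) | C/C1=C/[C@H]2OC(=O)C(=C)[C@@H]2[C@H](OC(=O)CC(C)C)[C@H]3OC(C)(C)O[C@@]3(C)C#CC1=O | intermediate
26 | 9,10-diol of 25 (γ-hydroxy ynone; 6R,7S,8S,9R,10S) | C/C1=C/[C@H]2OC(=O)C(=C)[C@@H]2[C@H](OC(=O)CC(C)C)[C@@H](O)[C@@](C)(O)C#CC1=O | intermediate
27 | 1,3-diketone from hydration of 26 at C1 | C/C1=C/[C@H]2OC(=O)C(=C)[C@@H]2[C@H](OC(=O)CC(C)C)[C@@H](O)[C@@](C)(O)C(=O)CC1=O | intermediate (not isolated)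
28 | lobatin B (6R,7S,8S,9R,10R,4Z) | C=C1C(=O)O[C@@H]2/C=C(/C)C3=CC(=O)[C@](C)(O3)[C@H](O)[C@@H](OC(=O)CC(C)C)[C@@H]12 | target

## Step count and least certain steps

Total: 21 steps. Longest linear sequence: 18 steps (from 1 through steps 1, 2, 4–7 and 10–21).

**Step 18 (key step).** The strained 10-exo closure may be outrun by intermolecular coupling, or the ynal may be lost by reduction or pinacol coupling at divalent chromium before the alkenylchromium species reaches it. Fallback: set out from 23 and oxidise the aldehyde (NaClO2, NaH2PO4, 2-methylbut-2-ene) to the ynoic acid F1. Protodecarboxylation (CuCl cat., Et3N, MeCN, 60 °C) gives the terminal alkyne F2. A carbonylative Sonogashira macrocyclisation (PdCl2(PPh3)2, Et3N, CO 1 atm, high dilution) then lets carbon monoxide supply C3 and forms both C2–C3 and C3–C4 on palladium, coming back to the route at 25.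

**Step 10.** The aqueous allylindium transition state may give poor face selectivity at C7 or an eroded syn preference, because coordination of O8 to indium competes with water. Fallback: set out from 10, acetylate (Ac2O, DMAP) to the acetate F3, and convert it by palladium-catalysed SN2′ borylation (Pd2(dba)3, B2pin2) into the (E)-allylboronate F4 (C8 cis to the borylmethyl group). Sc(OTf)3-catalysed allylboration of 15 in toluene at −78 °C then proceeds through a tight boron-centred chair in which only the steric bias of the C9 branch operates, coming back at 16.

**Step 12.** Retention may compete with inversion, either by activation of the carboxyl group as an acyloxyphosphonium ion or by ionisation at the allylic C6. Fallback: set out from 16 and mesylate the C6 hydroxyl (MsCl, Et3N, −20 °C) to the mesylate F5. On warming in MeCN the ester carbonyl oxygen displaces the mesylate intramolecularly with inversion and the methyl group is lost to methanesulfonate, coming back at 18.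

**Step 14.** Acylation may also occur at O9, twice, or be followed by acyl migration; the free C8 hydroxyl of 19 could also attack the lactone carbonyl (translactonisation). Fallback: set out from 18 and equilibrate the acetal under anhydrous acid (camphorsulfonic acid cat., acetone/2,2-dimethoxypropane) so that it moves to the fully substituted O9/O10 position, giving the 8-hydroxy 9,10-acetonide F6. O8 is then the only free secondary hydroxyl, and acylation as in step 14 comes back at 21, skipping 19 and 20.

**Step 4.** Chelation may compete with the Felkin–Anh pathway and lower the selectivity at C10, or the methyl ketone may be enolised. Fallback: set out from 2 and add one equivalent of 6 to give the ynone Weinreb amide F7. Addition of MeMgBr in Et2O/CH2Cl2 at −78 °C under Cram chelate control (magnesium bridging the ketone and O9) puts the methyl group on the face that gives the same 10S carbinol, coming back at 7.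

**Step 21.** O9 may close onto C3 in a six-membered mode and give a dihydropyranone, or the gold catalyst may be diverted by the conjugated enyne. Fallback: set out from 26 and silylate the secondary O9 selectively (Et3SiCl, imidazole, 0 °C; the tertiary O10 stays free) to the 9-triethylsilyl ether F8. The same gold-catalysed cyclisation, now with O10 as the only hydroxyl, gives lobatin B 9-triethylsilyl ether F9, and HF·pyridine in THF comes back at 28.

## Further compounds

F1 | step 18 | ynoic acid from 23 (C3 carboxylic acid) | I/C(C)=C\[C@H]1OC(=O)C(=C)[C@@H]1[C@H](OC(=O)CC(C)C)[C@H]2OC(C)(C)O[C@@]2(C)C#CC(=O)O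
F2 | step 18 | terminal alkyne lacking C3 | I/C(C)=C\[C@H]1OC(=O)C(=C)[C@@H]1[C@H](OC(=O)CC(C)C)[C@H]2OC(C)(C)O[C@@]2(C)C#C
F3 | step 10 | C7 acetate of 10 | COC(=O)C(=C)C(OC(C)=O)[C@@H]1OC(C)(C)O[C@H]1[C@@](C)(O)C#CCOCc1ccc(OC)cc1
F4 | step 10 | (E)-allylboronate, pinacol ester, from F3 | COC(=O)/C(CB1OC(C)(C)C(C)(C)O1)=C/[C@@H]1OC(C)(C)O[C@H]1[C@@](C)(O)C#CCOCc1ccc(OC)cc1
F5 | step 12 | C6 methanesulfonate of 16 | I/C(C)=C\[C@H](OS(C)(=O)=O)[C@H](C(=C)C(=O)OC)[C@@H]1OC(C)(C)O[C@H]1[C@@](C)(O)C#CCOCc1ccc(OC)cc1
F6 | step 14 | 8-hydroxy 9,10-acetonide isomer of 18 | I/C(C)=C\[C@H]1OC(=O)C(=C)[C@@H]1[C@H](O)[C@H]2OC(C)(C)O[C@@]2(C)C#CCOCc3ccc(OC)cc3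
F7 | step 4 | ynone Weinreb amide | CON(C)C(=O)[C@@H]1OC(C)(C)O[C@H]1C(=O)C#CCOCc1ccc(OC)cc1
F8 | step 21 | 9-triethylsilyl ether of 26 | C/C1=C/[C@H]2OC(=O)C(=C)[C@@H]2[C@H](OC(=O)CC(C)C)[C@@H](O[Si](CC)(CC)CC)[C@@](C)(O)C#CC1=O
F9 | step 21 | lobatin B 9-triethylsilyl ether | C=C1C(=O)O[C@@H]2/C=C(/C)C3=CC(=O)[C@](C)(O3)[C@H](O[Si](CC)(CC)CC)[C@@H](OC(=O)CC(C)C)[C@@H]12
A1 | alternative 1 | furanone-bridged bicycle with 8,9-acetonide, C11 as CH2 | C1C(=O)O[C@@H]2/C=C(/C)C3=CC(=O)[C@](C)(O3)[C@@H]4OC(C)(C)O[C@H]4[C@@H]12
A2 | alternative 1 | nine-membered lactone with C10 acetyl group, 8,9-acetonide | C1C(=O)O[C@@H]2/C=C(/C)C(=O)O[C@@](C)(C(C)=O)[C@@H]3OC(C)(C)O[C@H]3[C@@H]12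
A3 | alternative 2 | bicyclic 8,9-diol lacking the methylene and the ester | C1C(=O)O[C@@H]2/C=C(/C)C3=CC(=O)[C@](C)(O3)[C@H](O)[C@@H](O)[C@@H]12
A4 | alternative 2 | seco C8,C9 dialdehyde | O=C[C@H]1CC(=O)O[C@@H]1/C=C(/C)C1=CC(=O)[C@@](C)(C=O)O1
A5 | alternative 3 | lobatin B 9-triethylsilyl ether | C=C1C(=O)O[C@@H]2/C=C(/C)C3=CC(=O)[C@](C)(O3)[C@H](O[Si](CC)(CC)CC)[C@@H](OC(=O)CC(C)C)[C@@H]12
A6 | alternative 3 | seco diene (C6 vinyl, C3 isopropenyl on the furanone) | C=C[C@H]1OC(=O)C(=C)[C@@H]1[C@H](OC(=O)CC(C)C)[C@@H](O[Si](CC)(CC)CC)[C@@]1(C)OC(C(C)=C)=CC1=O
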